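**Target:** (Z)-7-[(1R,2R,3R)-3-hydroxy-2-[(3S,7R)-3,7-dihydroxyoctyl]-5-oxocyclopentyl]hept-5-enoic acid, i.e. 13,14-dihydro-19(R)-hydroxy-PGE2 (8R,11R,12R,15S,19R; 5Z). Prostaglandin numbering is used for positions.

**Retrosynthetic overview**
1. Target ⇐ enzymatic ester hydrolysis and HF desilylation of the tris-silylated methyl ester 28.
2. 28 ⇐ one-pot three-component coupling: C12–C13 by conjugate addition of the C13–C20 alkylcopper (from iodide 12) to (R)-4-silyloxycyclopentenone 23, then C7–C8 by trapping the enolate with (Z)-allylic iodide 18.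
3. 12 ⇐ (R)-propylene oxide (C19) + butenyl Grignard; asymmetric allylboration sets C15; ozonolysis/reduction and iodination give C13–I.
4. 18 ⇐ hex-5-ynoic acid (hydroxymethylation, esterification, cis-semihydrogenation, iodination); 23 ⇐ meso cyclopent-4-ene-1,3-diol (lipase desymmetrisation, silylation, deacetylation, oxidation).
5. Ring order: the single carbocycle is never built; it is carried in from the cyclopentenediol, and C11 controls C12 and C8.

Assumption: TBS = tert-butyldimethylsilyl (TBSO = its ether); but-3-enylmagnesium bromide and (+)-B-allyldiisopinocampheylborane (the reagent derived from (−)-α-pinene) are bought as solutions.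

**Lower side chain (C13–C20)**

Step 1
Reactants: 1 (R)-2-methyloxirane; 2 but-3-enylmagnesium bromide
Product: 3 (R)-hept-6-en-2-ol
Conditions: CuI (10 mol %), THF, −30 → 0 °C; then H2O
Reagents that add atoms: none
Why: Copper-catalysed Grignard opening of a terminal epoxide is SN2 at the unsubstituted carbon, so the (R) carbinol centre (future C19) is carried over untouched.

Step 2
Reactants: 3 (R)-hept-6-en-2-ol
Product: 4 (R)-tert-butyl(hept-6-en-2-yloxy)dimethylsilane
Conditions: TBSCl, imidazole, DMF, rt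
Reagents that add atoms: tert-butyldimethylsilyl chloride (TBSCl), CC(C)(C)[Si](C)(C)Cl
Why: Standard imidazole-promoted silylation of a secondary alcohol gives an ether that survives ozone, boranes, organolithium and organocopper reagents.

Step 3
Reactants: 4 (R)-tert-butyl(hept-6-en-2-yloxy)dimethylsilane
Product: 6 (R)-5-(TBSO)hexanal, via secondary ozonide 5 (not isolated)
Conditions: O3, CH2Cl2, −78 °C; then PPh3, −78 °C → rt
Reagents that add atoms: ozone, [O-][O+]=O
Why: Ozonolysis with reductive phosphine work-up cleaves the terminal alkene to the one-carbon-shorter aldehyde (future C15) without touching the silyl ether.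

Step 4
Reactants: 6 (R)-5-(TBSO)hexanal
Product: 8 (4S,8R)-8-(TBSO)non-1-en-4-ol, via diisopinocampheylborinate 7 (not isolated)
Conditions: (+)-Ipc2B(allyl), Et2O, −78 °C, 3 h; then 3 M NaOH, 30% H2O2, 0 °C → rt
Reagents that add atoms: (+)-B-allyldiisopinocampheylborane, C=CCB([C@H]1C[C@H]2C[C@@H]([C@@H]1C)C2(C)C)[C@H]1C[C@H]2C[C@@H]([C@@H]1C)C2(C)C
Why: Brown asymmetric allylboration through a chair six-membered transition state delivers allyl to the Re face of the unbranched aldehyde, setting the (S) carbinol (future C15) under reagent control with no influence from remote C19.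

Step 5
Reactants: 8 (4S,8R)-8-(TBSO)non-1-en-4-ol
Product: 9 (4S,8R)-4,8-bis(TBSO)non-1-ene
Conditions: TBSCl, imidazole, DMF, 40 °C
Reagents that add atoms: tert-butyldimethylsilyl chloride (TBSCl), CC(C)(C)[Si](C)(C)Cl
Why: Silylation of the new secondary alcohol gives both side-chain hydroxyls the same protecting group, removable together at the end.

Step 6
Reactants: 9 (4S,8R)-4,8-bis(TBSO)non-1-ene
Product: 11 (3S,7R)-3,7-bis(TBSO)octan-1-ol, via secondary ozonide 10 (not isolated)
Conditions: O3, CH2Cl2, −78 °C; then NaBH4, MeOH, −78 °C → rt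
Reagents that add atoms: ozone, [O-][O+]=O
Why: Ozonolysis with borohydride work-up excises the terminal carbon and gives the primary alcohol (future C13) directly, no stereocentre being involved.

Step 7
Reactants: 11 (3S,7R)-3,7-bis(TBSO)octan-1-ol
Product: 12 (3S,7R)-3,7-bis(TBSO)-1-iodooctane
Conditions: I2, PPh3, imidazole, CH2Cl2, 0 °C → rt
Reagents that add atoms: iodine, II
Why: Appel-type (Garegg–Samuelsson) iodination converts the primary alcohol to the iodide by SN2 on the alkoxyphosphonium ion under neutral conditions that leave the silyl ethers alone.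

**Upper side chain (C1–C7)**

Step 8
Reactants: 13 hex-5-ynoic acid
Product: 15 7-hydroxyhept-5-ynoic acid, via magnesium dianion 14 (not isolated)
Conditions: EtMgBr (2.2 equiv), THF, 0 → 45 °C; then (CH2O)n, 45 °C; then 1 M HCl, 0 °C
Reagents that add atoms: paraformaldehyde (as formaldehyde), C=O
Why: Two equivalents of Grignard give the carboxylate/alkynylmagnesium dianion, in which only the acetylide carbon is nucleophilic enough to add to formaldehyde (alkynyl Grignard hydroxymethylation).

Step 9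
Reactants: 15 7-hydroxyhept-5-ynoic acid
Product: 16 methyl 7-hydroxyhept-5-ynoate
Conditions: MeOH, H2SO4 (cat.), rt
Reagents that add atoms: methanol, CO
Why: Fischer esterification in excess methanol is selective for the acid, and the propargylic alcohol is inert under these conditions.

Step 10
Reactants: 16 methyl 7-hydroxyhept-5-ynoate
Product: 17 methyl (Z)-7-hydroxyhept-5-enoate
Conditions: H2 (1 atm), Pd/CaCO3 poisoned by Pb(OAc)2 (Lindlar), quinoline, EtOAc, rt
Reagents that add atoms: none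
Why: Lindlar semihydrogenation adds hydrogen syn on the poisoned palladium surface and stops at the (Z)-alkene.

Step 11
Reactants: 17 methyl (Z)-7-hydroxyhept-5-enoate
Product: 18 methyl (Z)-7-iodohept-5-enoate
Conditions: I2, PPh3, imidazole, CH2Cl2, 0 °C, dark; used at once
Reagents that add atoms: iodine, II
Why: Appel-type iodination of the allylic alcohol is fast and neutral at 0 °C, so the (Z) geometry is kept, provided the labile iodide is used immediately.

**Cyclopentenone**

Step 12
Reactants: 19 cis-cyclopent-4-ene-1,3-diol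
Product: 20 (1S,4R)-4-hydroxycyclopent-2-en-1-yl acetate
Conditions: porcine pancreatic lipase (pancreatin), vinyl acetate, Et3N, THF, rt
Reagents that add atoms: vinyl acetate, CC(=O)OC=C
Why: Lipase-catalysed irreversible transesterification desymmetrises the meso diol by acylating only the (S)-configured carbinol, leaving the free hydroxyl on the (R) carbon that becomes C11.

Step 13
Reactants: 20 (1S,4R)-4-hydroxycyclopent-2-en-1-yl acetate
Product: 21 (1S,4R)-4-(TBSO)cyclopent-2-en-1-yl acetate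
Conditions: TBSCl, imidazole, DMF, rt
Reagents that add atoms: tert-butyldimethylsilyl chloride (TBSCl), CC(C)(C)[Si](C)(C)Cl
Why: Silylation of the free allylic alcohol fixes the differentiation of the two oxygens achieved by the enzyme.

Step 14
Reactants: 21 (1S,4R)-4-(TBSO)cyclopent-2-en-1-yl acetate
Product: 22 (1S,4R)-4-(TBSO)cyclopent-2-en-1-ol
Conditions: K2CO3 (cat.), MeOH, 0 °C → rt
Reagents that add atoms: none
Why: Base-catalysed methanolysis (transesterification) removes the acetate without affecting the silyl ether or either stereocentre.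

Step 15
Reactants: 22 (1S,4R)-4-(TBSO)cyclopent-2-en-1-ol
Product: 23 (R)-4-(TBSO)cyclopent-2-en-1-one
Conditions: MnO2, CH2Cl2, rt
Reagents that add atoms: none
Why: MnO2 oxidises the allylic alcohol to the enone under neutral conditions that neither epimerise nor eliminate the silyloxy-bearing centre.

**Coupling and endgame**

Step 16
Reactants: 12 (3S,7R)-3,7-bis(TBSO)-1-iodooctane; 23 (R)-4-(TBSO)cyclopent-2-en-1-one; 18 methyl (Z)-7-iodohept-5-enoate
Product: 28 methyl (Z)-7-[(1R,2R,3R)-2-[(3S,7R)-3,7-bis(TBSO)octyl]-3-(TBSO)-5-oxocyclopentyl]hept-5-enoate, via alkyllithium 24 (not isolated), via alkylcopper tributylphosphine complex 25 (not isolated), via lithium enolate 26 (not isolated), via triphenyltin enolate 27 (not isolated)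
Conditions: 12, t-BuLi (2.1 equiv), Et2O, −78 °C; CuI (1.0 equiv), PBu3 (2.6 equiv), THF, −78 °C; 23, −78 °C, 1 h; HMPA, Ph3SnCl (1.0 equiv), −78 → −30 °C; 18 (3–5 equiv), −30 → −20 °C, 12 h
Reagents that add atoms: none
Why: In this Noyori three-component coupling the alkylcopper adds conjugately anti to the C11 silyloxy group (setting C12), and the weakly basic tin enolate is then alkylated by the allylic iodide anti to the new C12 chain (setting C8 trans) without equilibrating or eliminating the β-silyloxy group.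

Step 17
Reactants: 28 methyl (Z)-7-[(1R,2R,3R)-2-[(3S,7R)-3,7-bis(TBSO)octyl]-3-(TBSO)-5-oxocyclopentyl]hept-5-enoate
Product: 29 methyl (Z)-7-[(1R,2R,3R)-3-hydroxy-2-[(3S,7R)-3,7-dihydroxyoctyl]-5-oxocyclopentyl]hept-5-enoate
Conditions: HF·pyridine, MeCN, 0 °C → rt
Reagents that add atoms: none
Why: Buffered HF removes all three silyl ethers under mildly acidic conditions that do not dehydrate the β-hydroxy ketone or epimerise C8.

Step 18
Reactants: 29 methyl (Z)-7-[(1R,2R,3R)-3-hydroxy-2-[(3S,7R)-3,7-dihydroxyoctyl]-5-oxocyclopentyl]hept-5-enoate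
Product: 30 (Z)-7-[(1R,2R,3R)-3-hydroxy-2-[(3S,7R)-3,7-dihydroxyoctyl]-5-oxocyclopentyl]hept-5-enoic acid
Conditions: porcine liver esterase, 0.1 M phosphate buffer (pH 8)/acetone, 30 °C
Reagents that add atoms: water, O
Why: Enzymatic ester hydrolysis at near-neutral pH frees the acid while avoiding the base-induced β-elimination to the cyclopentenone that chemical saponification would cause.

**Compound list**

1 | (R)-2-methyloxirane ((R)-propylene oxide) | C[C@@H]1CO1 | starting material
2 | but-3-enylmagnesium bromide (solution in THF) | C=CCC[Mg]Br | starting material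
3 | (R)-hept-6-en-2-ol | C[C@@H](O)CCCC=C | intermediate
4 | (R)-tert-butyl(hept-6-en-2-yloxy)dimethylsilane | C[C@@H](O[Si](C)(C)C(C)(C)C)CCCC=C | intermediate
5 | 3-[(4R)-4-(TBSO)pentyl]-1,2,4-trioxolane, secondary ozonide of 4, mixture at the ring carbon (not isolated) | C[C@@H](O[Si](C)(C)C(C)(C)C)CCCC1OCOO1 | intermediate
6 | (R)-5-(TBSO)hexanal | C[C@@H](O[Si](C)(C)C(C)(C)C)CCCC=O | intermediate
7 | [(4S,8R)-8-(TBSO)non-1-en-4-yl] diisopinocampheylborinate (not isolated) | C[C@@H](O[Si](C)(C)C(C)(C)C)CCC[C@H](OB([C@H]1C[C@H]2C[C@@H]([C@@H]1C)C2(C)C)[C@H]1C[C@H]2C[C@@H]([C@@H]1C)C2(C)C)CC=C | intermediate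
8 | (4S,8R)-8-(TBSO)non-1-en-4-ol | C[C@@H](O[Si](C)(C)C(C)(C)C)CCC[C@H](O)CC=C | intermediate
9 | (4S,8R)-4,8-bis(TBSO)non-1-ene | C[C@@H](O[Si](C)(C)C(C)(C)C)CCC[C@H](O[Si](C)(C)C(C)(C)C)CC=C | intermediate
10 | 3-[(2S,6R)-2,6-bis(TBSO)heptyl]-1,2,4-trioxolane, secondary ozonide of 9, mixture at the ring carbon (not isolated) | C[C@@H](O[Si](C)(C)C(C)(C)C)CCC[C@H](O[Si](C)(C)C(C)(C)C)CC1OCOO1 | intermediate
11 | (3S,7R)-3,7-bis(TBSO)octan-1-ol | C[C@@H](O[Si](C)(C)C(C)(C)C)CCC[C@H](O[Si](C)(C)C(C)(C)C)CCO | intermediate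
12 | (3S,7R)-3,7-bis(TBSO)-1-iodooctane | C[C@@H](O[Si](C)(C)C(C)(C)C)CCC[C@H](O[Si](C)(C)C(C)(C)C)CCI | intermediate
13 | hex-5-ynoic acid | C#CCCCC(=O)O | starting material
14 | bromomagnesium 6-(bromomagnesio)hex-5-ynoate, dianion of 13 (not isolated) | Br[Mg]C#CCCCC(=O)O[Mg]Br | intermediate
15 | 7-hydroxyhept-5-ynoic acid | OCC#CCCCC(=O)O | intermediate
16 | methyl 7-hydroxyhept-5-ynoate | COC(=O)CCCC#CCO | intermediate
17 | methyl (Z)-7-hydroxyhept-5-enoate | COC(=O)CCC/C=C\CO | intermediate
18 | methyl (Z)-7-iodohept-5-enoate | COC(=O)CCC/C=C\CI | intermediate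
19 | cis-cyclopent-4-ene-1,3-diol (meso, 1R,3S) | O[C@@H]1C=C[C@H](O)C1 | starting material
20 | (1S,4R)-4-hydroxycyclopent-2-en-1-yl acetate | CC(=O)O[C@@H]1C=C[C@H](O)C1 | intermediate
21 | (1S,4R)-4-(TBSO)cyclopent-2-en-1-yl acetate | CC(=O)O[C@@H]1C=C[C@H](O[Si](C)(C)C(C)(C)C)C1 | intermediate
22 | (1S,4R)-4-(TBSO)cyclopent-2-en-1-ol | O[C@@H]1C=C[C@H](O[Si](C)(C)C(C)(C)C)C1 | intermediate
23 | (R)-4-(TBSO)cyclopent-2-en-1-one | O=C1C=C[C@H](O[Si](C)(C)C(C)(C)C)C1 | intermediate
24 | [(3R,7R)-3,7-bis(TBSO)octyl]lithium (not isolated) | C[C@@H](O[Si](C)(C)C(C)(C)C)CCC[C@H](O[Si](C)(C)C(C)(C)C)CC[Li] | intermediate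
25 | [(3S,7R)-3,7-bis(TBSO)octyl]copper tributylphosphine complex (not isolated) | C[C@@H](O[Si](C)(C)C(C)(C)C)CCC[C@H](O[Si](C)(C)C(C)(C)C)CC[Cu-][P+](CCCC)(CCCC)CCCC | intermediate
26 | lithium (3R,4R)-3-[(3S,7R)-3,7-bis(TBSO)octyl]-4-(TBSO)cyclopent-1-en-1-olate, drawn as the lithium enolate with CuI·PBu3 released (not isolated) | C[C@@H](O[Si](C)(C)C(C)(C)C)CCC[C@H](O[Si](C)(C)C(C)(C)C)CC[C@H]1[C@H](O[Si](C)(C)C(C)(C)C)CC(O[Li])=C1 | intermediate
27 | triphenyltin enolate: [(3R,4R)-3-[(3S,7R)-3,7-bis(TBSO)octyl]-4-(TBSO)cyclopent-1-en-1-yl]oxy(triphenyl)stannane (not isolated) | C[C@@H](O[Si](C)(C)C(C)(C)C)CCC[C@H](O[Si](C)(C)C(C)(C)C)CC[C@H]1[C@H](O[Si](C)(C)C(C)(C)C)CC(O[Sn](c2ccccc2)(c2ccccc2)c2ccccc2)=C1 | intermediate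
28 | methyl (Z)-7-[(1R,2R,3R)-2-[(3S,7R)-3,7-bis(TBSO)octyl]-3-(TBSO)-5-oxocyclopentyl]hept-5-enoate | C[C@@H](O[Si](C)(C)C(C)(C)C)CCC[C@H](O[Si](C)(C)C(C)(C)C)CC[C@H]1[C@H](O[Si](C)(C)C(C)(C)C)CC(=O)[C@@H]1C/C=C\CCCC(=O)OC | intermediate
29 | methyl (Z)-7-[(1R,2R,3R)-3-hydroxy-2-[(3S,7R)-3,7-dihydroxyoctyl]-5-oxocyclopentyl]hept-5-enoate | C[C@@H](O)CCC[C@H](O)CC[C@H]1[C@H](O)CC(=O)[C@@H]1C/C=C\CCCC(=O)OC | intermediate
30 | (Z)-7-[(1R,2R,3R)-3-hydroxy-2-[(3S,7R)-3,7-dihydroxyoctyl]-5-oxocyclopentyl]hept-5-enoic acid (CNP0414125.1) | C[C@@H](O)CCC[C@H](O)CC[C@H]1[C@H](O)CC(=O)[C@@H]1C/C=C\CCCC(=O)O | target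

**Step count**

Total: 18 steps. Longest linear sequence: 10 steps (steps 1–7, 16, 17, 18); the other two branches are 7 steps each to the target (8–11 or 12–15, then 16–18).

**Steps most likely to fail, with fallbacks**

Step 16 (three-component coupling). The weak point is trapping the enolate with the labile (Z)-allylic iodide: proton transfer, loss of the C11 silyloxy group or Z/E scrambling of 18 can compete. The fallback sets out from 16: iodination (I2, PPh3, imidazole) gives methyl 7-iodohept-5-ynoate F1. The same one-pot sequence from 12 and 23 (through 24–27) is then run with F1 as the electrophile, giving methyl 7-[(1R,2R,3R)-2-[(3S,7R)-3,7-bis(TBSO)octyl]-3-(TBSO)-5-oxocyclopentyl]hept-5-ynoate F2. Semihydrogenation of F2 (H2, Pd/CaCO3 poisoned by Pb(OAc)2, quinoline) creates the cis-alkene after the coupling and comes back to the route at 28. The propargylic iodide is a better SN2 partner, cannot isomerise, and the alkyne is the only unsaturation left to reduce.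

Step 8 (hydroxymethylation of the dianion). The bis-magnesium salt may be poorly soluble and react sluggishly or give oligomeric formaldehyde adducts. The fallback sets out from 13 and builds C7 by cross-coupling instead. Fischer esterification gives methyl hex-5-ynoate F3. Iodination of the terminal alkyne (N-iodosuccinimide, AgNO3 cat., acetone) gives methyl 6-iodohex-5-ynoate F4. cis-Reduction with diimide (2-nitrobenzenesulfonylhydrazide, Et3N) gives methyl (Z)-6-iodohex-5-enoate F5. Stille hydroxymethylation (Bu3SnCH2OH, Pd(PPh3)4, dioxane, 80 °C) proceeds with retention of geometry and comes back to the route at 17, bypassing 15 and 16.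

Step 4 (Brown allylboration). Any erosion of enantioselectivity gives the C15 epimer as a 1,5-diastereomer that is practically inseparable, and it would be carried into the coupling. The fallback sets out from 6 and sets C15 by catalytic hydrogenation. Roskamp homologation (methyl diazoacetate, SnCl2 cat., CH2Cl2) gives methyl (7R)-7-(TBSO)-3-oxooctanoate F6. Noyori hydrogenation (H2, RuCl2[(S)-BINAP], MeOH, 50 °C) gives methyl (3S,7R)-7-(TBSO)-3-hydroxyoctanoate F7. Silylation (TBSCl, imidazole) gives methyl (3S,7R)-3,7-bis(TBSO)octanoate F8. Reduction with DIBAL-H (iBu2AlH, CH2Cl2, −78 → 0 °C) comes back to the route at 11, bypassing 7–10.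

**Further compounds**

F1 | step 16 | methyl 7-iodohept-5-ynoate | COC(=O)CCCC#CCI
F2 | step 16 | methyl 7-[(1R,2R,3R)-2-[(3S,7R)-3,7-bis(TBSO)octyl]-3-(TBSO)-5-oxocyclopentyl]hept-5-ynoate | C[C@@H](O[Si](C)(C)C(C)(C)C)CCC[C@H](O[Si](C)(C)C(C)(C)C)CC[C@H]1[C@H](O[Si](C)(C)C(C)(C)C)CC(=O)[C@@H]1CC#CCCCC(=O)OC
F3 | step 8 | methyl hex-5-ynoate | C#CCCCC(=O)OC
F4 | step 8 | methyl 6-iodohex-5-ynoate | IC#CCCCC(=O)OC
F5 | step 8 | methyl (Z)-6-iodohex-5-enoate | I/C=C\CCCC(=O)OC
F6 | step 4 | methyl (7R)-7-(TBSO)-3-oxooctanoate | C[C@@H](O[Si](C)(C)C(C)(C)C)CCCC(=O)CC(=O)OC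
F7 | step 4 | methyl (3S,7R)-7-(TBSO)-3-hydroxyoctanoate | C[C@@H](O[Si](C)(C)C(C)(C)C)CCC[C@H](O)CC(=O)OC
F8 | step 4 | methyl (3S,7R)-3,7-bis(TBSO)octanoate | C[C@@H](O[Si](C)(C)C(C)(C)C)CCC[C@H](O[Si](C)(C)C(C)(C)C)CC(=O)OC
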